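Everything rests on opening ring C of the upper flavan at O1–C2 and C3–C4. The feature exploited is that C4 is benzylic to both ring A and ring D while O1 is a phenolic oxygen of ring A, so O1–C8a–C4a–C4 is a latent ortho-quinone methide. One acid-catalysed [4+2] cycloaddition of that methide with (Z)-4-benzyloxystyryl acetate closes ring C, forms both bonds and sets C2, C3 and C4 together. Its precursor is perbenzylated (+)-catechin bearing at C8' a hydroxy(aryl)methyl group, the aryl part being ring A with one free ortho phenol. Short conventional sequences lead to both partners; ester cleavage and hydrogenolysis finish.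

Key step: step 10

Numbering: the upper flavan has rings A, C and B and atoms O1, C2 to C8a. The catechin unit has rings D, F and E and primed atoms. The units are joined C4–C8'. Monomeric catechin derivatives are named with plain chroman numbers, so chroman C8 is the later C8'.

Reading of the target: the upper unit is (2R,3R,4R), that is 2,3-cis-3,4-trans, with ring B and the C3 oxygen on the α face and ring D on the β face. The lower unit is (2'R,3'S), identical with (+)-catechin.

Design choices for the precursor:
- (a) The phenol that becomes O1 travels as an allyl ether. The carbinol flanked by two trioxygenated rings ionises with traces of acid, so it tolerates no acid-labile phenol mask.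
- (b) The carbinol is assembled from C8'-lithiated catechin and a ring A salicylaldehyde. Regiochemistry then rests on a selective bromination and on a symmetric aldehyde. No directed lithiation next to benzyl ethers and no separate formylation step are needed.

Assumption: which antipode of the binaphthyl phosphoric acid reinforces the bias of ring F cannot be derived on paper, so the acid is defined as the matched one and both antipodes are compared in the first run.

Step 1
Reactants: 1 (+)-catechin
Product: 2 tetra-O-benzylcatechin, (2R,3S)-5,7-bis(benzyloxy)-2-[3,4-bis(benzyloxy)phenyl]chroman-3-ol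
Conditions: BnBr (4.4 equiv), K2CO3, DMF, 0 °C to rt
Reagents that add atoms: benzyl bromide, BrCc1ccccc1
Why: Williamson ether synthesis in which carbonate deprotonates only the four phenols, so the secondary alcohol stays free and, since no strong base meets a free ring E phenol, C2' is not epimerised and both catechin stereocentres pass through unchanged.

Step 2
Reactants: 2 tetra-O-benzylcatechin
Product: 3 penta-O-benzylcatechin, (2R,3S)-3,5,7-tris(benzyloxy)-2-[3,4-bis(benzyloxy)phenyl]chroman
Conditions: NaH, BnBr, DMF, 0 °C to rt
Reagents that add atoms: benzyl bromide, BrCc1ccccc1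
Why: Williamson ether synthesis on the sodium alkoxide of the remaining alcohol removes the only protic, nucleophilic group that could quench the later aryllithium or trap the later cation, and it touches no stereocentre.

Step 3
Reactants: 3 penta-O-benzylcatechin
Product: 4 8-bromo-penta-O-benzylcatechin, (2R,3S)-8-bromo-3,5,7-tris(benzyloxy)-2-[3,4-bis(benzyloxy)phenyl]chroman
Conditions: NBS (1.0 equiv), CH2Cl2, −78 °C to 0 °C
Reagents that add atoms: N-bromosuccinimide, O=C1CCC(=O)N1Br
Why: Electrophilic aromatic bromination goes to ring D, the most electron-rich ring, and there to C8', which is flanked by the tied-back ring oxygen O1' and is less shielded than C6' between two benzyloxy groups, while one equivalent at low temperature should stop at the monobromide.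

Step 4
Reactants: 5 2,4,6-trihydroxybenzaldehyde
Product: 6 2,4-bis(benzyloxy)-6-hydroxybenzaldehyde
Conditions: BnBr (2.05 equiv), K2CO3, DMF, rt
Reagents that add atoms: benzyl bromide, BrCc1ccccc1
Why: Williamson ether synthesis with two equivalents of halide caps the para phenol and one ortho phenol, after which the last phenol is locked in a strong hydrogen bond to the aldehyde and is alkylated much more slowly.

Step 5
Reactants: 6 2,4-bis(benzyloxy)-6-hydroxybenzaldehyde
Product: 7 2-(allyloxy)-4,6-bis(benzyloxy)benzaldehyde
Conditions: allyl bromide, K2CO3, DMF, 50 °C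
Reagents that add atoms: allyl bromide, C=CCBr
Why: Williamson ether synthesis with a reactive allylic halide and gentle heating overcomes the chelated phenol and installs a mask that survives organolithium addition and leaves later without acid.

Step 6
Reactants: 4 8-bromo-penta-O-benzylcatechin; 7 2-(allyloxy)-4,6-bis(benzyloxy)benzaldehyde
Product: 9 [2-(allyloxy)-4,6-bis(benzyloxy)phenyl](penta-O-benzylcatechin-8-yl)methanol as both carbinol epimers, via 8-lithio-penta-O-benzylcatechin 8 (not isolated)
Conditions: 4 (1.1 equiv), n-BuLi (1.05 equiv), THF, −78 °C; then 7, −78 to −40 °C; H2O quench; Et3N-deactivated silica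
Reagents that add atoms: none
Why: Bromine–lithium exchange outruns benzylic deprotonation at −78 °C and the aryllithium adds 1,2 to the aldehyde (organolithium carbonyl addition), the new carbinol centre forming without control, which is harmless because step 10 makes it planar.

Step 7
Reactants: 9 allyl-protected diarylcarbinol
Product: 10 [2,4-bis(benzyloxy)-6-hydroxyphenyl](penta-O-benzylcatechin-8-yl)methanol, the ring A/ring D diarylcarbinol with free ortho phenol, as both carbinol epimers
Conditions: Pd(PPh3)4 (5 mol %), morpholine (5 equiv), THF, rt; Et3N-deactivated silica or used crude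
Reagents that add atoms: none
Why: Tsuji–Trost-type deallylation, in which zerovalent palladium ionises the aryl allyl ether and morpholine takes up the allyl group, runs under neutral to basic conditions, so benzyl ethers and the very acid-labile benzhydrol should both survive.

Step 8
Reactants: 11 4-(benzyloxy)benzaldehyde
Product: 12 1-(benzyloxy)-4-ethynylbenzene
Conditions: dimethyl (1-diazo-2-oxopropyl)phosphonate, K2CO3, MeOH/THF, rt
Reagents that add atoms: dimethyl (1-diazo-2-oxopropyl)phosphonate, CC(=O)C(=[N+]=[N-])P(=O)(OC)OC
Why: The Ohira–Bestmann variant of the Seyferth–Gilbert homologation turns a non-enolisable aryl aldehyde into the terminal alkyne in one operation under carbonate/methanol conditions that leave the benzyl ether alone.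

Step 9
Reactants: 12 1-(benzyloxy)-4-ethynylbenzene
Product: 13 (Z)-2-[4-(benzyloxy)phenyl]ethenyl acetate
Conditions: AcOH (1.3 equiv), Ru(methallyl)2(dppb) (2 mol %, dppb = Ph2P(CH2)4PPh2), toluene, 45 °C
Reagents that add atoms: acetic acid, CC(=O)O
Why: Ruthenium-catalysed anti-Markovnikov hydro-acyloxylation of a terminal alkyne, a reaction type in which this bis(methallyl) diphosphine complex adds H and carboxylate in an overall trans sense, should give the Z-enol ester as the kinetic product.

Step 10
Reactants: 10 ring A/ring D diarylcarbinol; 13 (Z)-2-[4-(benzyloxy)phenyl]ethenyl acetate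
Product: 15 octa-O-benzyl-3-O-acetyl-epiafzelechin-(4β→8)-catechin with (2R,3R,4R,2'R,3'S) configuration, via Z-ortho-quinone methide 14 (not isolated)
Conditions: 13 (3 equiv), 3,3'-bis(2,4,6-triisopropylphenyl)-1,1'-binaphthyl-2,2'-diyl hydrogen phosphate (10 mol %, enantiomer matched to the bias of ring F), 5 Å molecular sieves, toluene, 0 °C to rt, 10 added by syringe pump
Reagents that add atoms: none
Why: Proposed new method: the chiral phosphoric acid ionises the doubly donor-activated carbinol of 10 and, after loss of water, stays hydrogen-bonded to O1 of methide 14 (O1=C8a–C4a=C4), whereupon the acetoxy-bearing alkene carbon of 13 bonds to electrophilic C4 while O1 closes on the carbon next to ring B in an asynchronous inverse-electron-demand hetero-Diels–Alder reaction that regains the aromaticity of ring A. The closest known reaction type is the Brønsted-acid-catalysed [4+2] cycloaddition of methides from ortho-hydroxybenzhydrols with styrenes and beta-substituted styrenes to 2,4-diarylchromans, so only the enol ester as 2π partner and the di-ortho-substituted aryl group on the methide go beyond it. Ring C is the only ring closed, as a six-membered pyran by intermolecular [4π+2π] addition, and if bonding turns stepwise the second event is a 6-exo-trig capture of the para-benzyloxybenzyl cation by O1. C2 and C3 are linked by suprafacial addition to the Z alkene (2,3-cis), C4 is set relative to them by the methide geometry, because peri strain with the C5 benzyloxy group turns ring D towards O1 (Z, inside position) and an endo approach of ring B and the acetoxy group then leaves ring D trans to both (3,4-trans, 2,4-trans), and the absolute sense follows from bonding at the Si face of C4, which the phosphate pocket and the twisted ring D with its unlike ortho flanks (C7' benzyloxy against ring F) are meant to select. A stepwise closure should converge on the same triad, since the same peri strain keeps ring D pseudoaxial in the half-chair and ring B then takes the equatorial site cis to the axial acetate. The step needs O1-to-C2 regiochemistry, secured by the para-benzyloxy group of ring B outweighing the weakly donating ester oxygen, and chemoselectivity over self-condensation, secured because every free aromatic CH of 10 (C6, C8, C6') lies between two oxygen substituents, by the excess of 13 and by the slow addition of 10.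

Step 11
Reactants: 15 octa-O-benzyl 3-acetate
Product: 16 octa-O-benzyl-epiafzelechin-(4β→8)-catechin with free C3 hydroxyl
Conditions: NaOMe (0.3 equiv), MeOH/THF, rt
Reagents that add atoms: none
Why: Zemplén-type transesterification removes the only ester, and with every phenol still benzylated no quinone methide pathway is open, so C2, C3 and C4 should not epimerise.

Step 12
Reactants: 16 octa-O-benzyl-epiafzelechin-(4β→8)-catechin
Product: 17 Gambiriin C, epiafzelechin-(4β→8)-catechin
Conditions: H2 (1 atm), Pd(OH)2/C, THF/MeOH/H2O, rt
Reagents that add atoms: none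
Why: Catalytic hydrogenolysis of benzyl ethers under neutral conditions cleaves all eight O–CH2Ph bonds, while the cyclic benzylic C2–O1 bonds and the C4–C8' bond, which need acid or forcing conditions, should stay intact together with all five stereocentres.

Compound list
1 | (+)-catechin | Oc1cc(O)c2c(c1)O[C@H](c1ccc(O)c(O)c1)[C@@H](O)C2 | starting material
2 | tetra-O-benzylcatechin | O(Cc9ccccc9)c1cc(OCc9ccccc9)c2c(c1)O[C@H](c1ccc(OCc9ccccc9)c(OCc9ccccc9)c1)[C@@H](O)C2 | intermediate
3 | penta-O-benzylcatechin | O(Cc9ccccc9)c1cc(OCc9ccccc9)c2c(c1)O[C@H](c1ccc(OCc9ccccc9)c(OCc9ccccc9)c1)[C@@H](OCc9ccccc9)C2 | intermediate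
4 | 8-bromo-penta-O-benzylcatechin | Brc1c(OCc9ccccc9)cc(OCc9ccccc9)c2c1O[C@H](c1ccc(OCc9ccccc9)c(OCc9ccccc9)c1)[C@@H](OCc9ccccc9)C2 | intermediate
5 | 2,4,6-trihydroxybenzaldehyde | O=Cc1c(O)cc(O)cc1O | starting material
6 | 2,4-bis(benzyloxy)-6-hydroxybenzaldehyde | O=Cc1c(O)cc(OCc9ccccc9)cc1OCc9ccccc9 | intermediate
7 | 2-(allyloxy)-4,6-bis(benzyloxy)benzaldehyde | O=Cc1c(OCC=C)cc(OCc9ccccc9)cc1OCc9ccccc9 | intermediate
8 | 8-lithio-penta-O-benzylcatechin (not isolated) | [Li]c1c(OCc9ccccc9)cc(OCc9ccccc9)c2c1O[C@H](c1ccc(OCc9ccccc9)c(OCc9ccccc9)c1)[C@@H](OCc9ccccc9)C2 | intermediate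
9 | allyl-protected ring A/ring D diarylcarbinol, both carbinol epimers | OC(c1c(OCC=C)cc(OCc9ccccc9)cc1OCc9ccccc9)c3c(OCc9ccccc9)cc(OCc9ccccc9)c4c3O[C@H](c3ccc(OCc9ccccc9)c(OCc9ccccc9)c3)[C@@H](OCc9ccccc9)C4 | intermediate
10 | ring A (2-hydroxy)/ring D diarylcarbinol, both carbinol epimers | OC(c1c(O)cc(OCc9ccccc9)cc1OCc9ccccc9)c3c(OCc9ccccc9)cc(OCc9ccccc9)c4c3O[C@H](c3ccc(OCc9ccccc9)c(OCc9ccccc9)c3)[C@@H](OCc9ccccc9)C4 | intermediate
11 | 4-(benzyloxy)benzaldehyde | O=Cc1ccc(OCc9ccccc9)cc1 | starting material
12 | 1-(benzyloxy)-4-ethynylbenzene | C#Cc1ccc(OCc9ccccc9)cc1 | intermediate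
13 | (Z)-2-[4-(benzyloxy)phenyl]ethenyl acetate | CC(=O)O/C=C\c1ccc(OCc9ccccc9)cc1 | intermediate
14 | (Z)-3,5-bis(benzyloxy)-6-[(penta-O-benzylcatechin-8-yl)methylidene]cyclohexa-2,4-dien-1-one, ring D syn to the carbonyl oxygen (not isolated) | c3(/C=C1\C(=O)C=C(OCc9ccccc9)C=C1OCc9ccccc9)c(OCc9ccccc9)cc(OCc9ccccc9)c4c3O[C@H](c3ccc(OCc9ccccc9)c(OCc9ccccc9)c3)[C@@H](OCc9ccccc9)C4 | intermediate
15 | octa-O-benzyl-3-O-acetyl-epiafzelechin-(4β→8)-catechin | O(Cc9ccccc9)c1ccc([C@H]2Oc3cc(OCc9ccccc9)cc(OCc9ccccc9)c3[C@H](c3c(OCc9ccccc9)cc(OCc9ccccc9)c4c3O[C@H](c3ccc(OCc9ccccc9)c(OCc9ccccc9)c3)[C@@H](OCc9ccccc9)C4)[C@H]2OC(C)=O)cc1 | intermediate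
16 | octa-O-benzyl-epiafzelechin-(4β→8)-catechin | O(Cc9ccccc9)c1ccc([C@H]2Oc3cc(OCc9ccccc9)cc(OCc9ccccc9)c3[C@H](c3c(OCc9ccccc9)cc(OCc9ccccc9)c4c3O[C@H](c3ccc(OCc9ccccc9)c(OCc9ccccc9)c3)[C@@H](OCc9ccccc9)C4)[C@H]2O)cc1 | intermediate
17 | Gambiriin C | Oc1ccc([C@H]2Oc3cc(O)cc(O)c3[C@H](c3c(O)cc(O)c4c3O[C@H](c3ccc(O)c(O)c3)[C@@H](O)C4)[C@H]2O)cc1 | target

Total step count: 12. Longest linear sequence: 8 (steps 1, 2, 3, 6, 7, 10, 11, 12).

Steps most likely to fail

1. Step 10.
- Risk: the strongly stabilised and crowded methide may react too slowly with the weakly nucleophilic enol ester, so hydrolysis or acyl transfer of the ester and self-condensation of the carbinol could take over.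
- Risk: a fully stepwise course with bond rotation or acetoxonium participation would erode the 2,3-cis relationship.
- Risk: facial selectivity at C4 may be poor.
- Fallback: known flavan-4-yl cation coupling, setting out from 3 and returning at 15. Purchased (−)-epiafzelechin is benzylated on its three phenols (BnBr, K2CO3, DMF) to tri-O-benzyl-(−)-epiafzelechin F1. This is oxidised at C4 with DDQ in the presence of 2-ethoxyethanol (CH2Cl2, rt) to 4β-(2-ethoxyethoxy)-tri-O-benzylepiafzelechin F2. Acetylation (Ac2O, pyridine, DMAP) gives 3-O-acetyl-4β-(2-ethoxyethoxy)-tri-O-benzylepiafzelechin F3. TMSOTf (CH2Cl2, −78 °C) ionises F3 in the presence of an excess of 3. The C4 cation, covered on its α face by the participating acetate, should be taken up by C8' of 3 from the β face to give 15, and unreacted 3 is recovered.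

2. Step 6.
- Risk: addition of a di-ortho-substituted aryllithium to a di-ortho-substituted, donor-deactivated aldehyde may be slow. Protonation of the aryllithium, or anion translocation to a benzylic position followed by Wittig rearrangement, could then compete.
- Fallback: reversed polarity without a phenol mask, setting out from 4 and returning at 10. Aryllithium 8 is trapped with the small electrophile DMF to give 8-formyl-penta-O-benzylcatechin F4. Purchased 3,5-bis(benzyloxy)phenol is converted with EtMgBr (Et2O, then toluene) into bromomagnesium 3,5-bis(benzyloxy)phenoxide F5. This adds to F4 through a six-membered magnesium chelate, only ortho to the phenoxide oxygen (both ortho sites are equivalent). The product is 10 directly, so steps 4, 5 and 7 are not needed.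

3. Step 9.
- Risk: regio- and Z-selectivity may erode, because the electron-rich alkyne is prone to Markovnikov addition and to dimerisation, and Z-to-E isomerisation may set in on prolonged heating.
- Fallback: geometry secured by separation instead of catalyst control, setting out from 12 and returning at 13. Hydroboration with dicyclohexylborane and oxidation with NaBO3 (anti-Markovnikov hydration) gives [4-(benzyloxy)phenyl]acetaldehyde F6. Enol acetylation (Ac2O, Et3N, DMAP, CH2Cl2) gives 13 together with (E)-2-[4-(benzyloxy)phenyl]ethenyl acetate F7, and the two isomers are separated by chromatography.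

Further compounds
F1 | step 10 | tri-O-benzyl-(−)-epiafzelechin | O(Cc9ccccc9)c1ccc([C@H]2Oc3cc(OCc9ccccc9)cc(OCc9ccccc9)c3C[C@H]2O)cc1
F2 | step 10 | 4β-(2-ethoxyethoxy)-tri-O-benzylepiafzelechin | O(Cc9ccccc9)c1ccc([C@H]2Oc3cc(OCc9ccccc9)cc(OCc9ccccc9)c3[C@H](OCCOCC)[C@H]2O)cc1
F3 | step 10 | 3-O-acetyl-4β-(2-ethoxyethoxy)-tri-O-benzylepiafzelechin | O(Cc9ccccc9)c1ccc([C@H]2Oc3cc(OCc9ccccc9)cc(OCc9ccccc9)c3[C@H](OCCOCC)[C@H]2OC(C)=O)cc1
F4 | step 6 | 8-formyl-penta-O-benzylcatechin | O=Cc1c(OCc9ccccc9)cc(OCc9ccccc9)c2c1O[C@H](c1ccc(OCc9ccccc9)c(OCc9ccccc9)c1)[C@@H](OCc9ccccc9)C2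
F5 | step 6 | bromomagnesium 3,5-bis(benzyloxy)phenoxide | Br[Mg]Oc1cc(OCc9ccccc9)cc(OCc9ccccc9)c1
F6 | step 9 | [4-(benzyloxy)phenyl]acetaldehyde | O=CCc1ccc(OCc9ccccc9)cc1
F7 | step 9 | (E)-2-[4-(benzyloxy)phenyl]ethenyl acetate | CC(=O)O/C=C/c1ccc(OCc9ccccc9)cc1
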